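**Strategy**

- All seven diaryl ether C–O bonds are cut, one ring at a time from the ring H end. Six (A–B, B–C, C–D, E–F, F–G, G–H) are cut between a phenol oxygen and C1 of a ring that enters as a 3,4,5-trialkoxybenzyne. The seventh (D–E) is cut by taking ring E apart into a squarate ester and a methoxyvinyl unit.
- Enabling feature: rings B, C, D, F, G and H each carry oxygen on C3, C4 and C5, with the ether carbon C1 meta to O-3. C2 is H (B, D, F, H) or the next ether oxygen (C, G). This is the C1/C2 pattern left when a phenoxide and an electrophile (H or I) add across such an aryne.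
- Only the ether from C4 of ring D to C1 of ring E has four ortho oxygens and no ortho C–H. Ring E is therefore grown on that oxygen: squarate ester, 1,2-addition, 4π opening, 6π closure.
- Forward order: A, B, C (aryloxy-iodination, then I to OH), D, E (ring built), F, G (aryloxy-iodination, then I to OH), H, then hydrogenolysis and demethylation.
- Stereochemistry: none to set. The target is achiral and only aryne regiochemistry matters; it is fixed by the alkoxy group next to the triple bond.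

Key step: step 20

Remark on the chemistry: the diaryl ether axes are assumed to rotate freely (no isolable atropisomers); ring E is carried as its trimethyl ether until the last step.

Convention: rings are lettered A to H along the chain; C1 of a ring is the carbon bound to the oxygen that joins it to the preceding ring. Ring A = 2,4,6-tris(benzyloxy)phenyl. Rings B and D = 3,5-bis(benzyloxy)-1,4-phenylene. Rings C and G = 3,4,5-tris(benzyloxy)-1,2-phenylene. Ring E = 4,5,6-trimethoxy-1,2-phenylene. Ring F = 2,2-diphenyl-1,3-benzodioxole-5,7-diyl (entered at C5, left through the oxygen on C7). Ring H = 3,4,5-tris(benzyloxy)phenyl. Benzynes 32 and 36 are each released from the same precursor in more than one step; each is entered as a non-isolated compound at the step where it first arises and is cited by its number afterwards.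

**Ring A phenol**

Step 1
Reactants: 1 2,4,6-trihydroxybenzaldehyde
Product: 2 2,4,6-tris(benzyloxy)benzaldehyde
Conditions: BnBr, K2CO3, DMF, 60 °C
Reagents that add atoms: benzyl bromide BrCc1ccccc1
Why: Williamson etherification; the formyl group lowers the carbon nucleophilicity of the phloroglucinol ring, so O-benzylation of all three phenoxides is favoured over C-benzylation.

Step 2
Reactants: 2 2,4,6-tris(benzyloxy)benzaldehyde
Product: 4 2,4,6-tris(benzyloxy)phenol, via aryl formate 3 (not isolated)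
Conditions: mCPBA, CH2Cl2, 0 °C to rt; then K2CO3 (cat.), MeOH, rt
Reagents that add atoms: meta-chloroperoxybenzoic acid OOC(=O)c1cccc(Cl)c1
Why: Baeyer–Villiger oxidation in which the electron-rich trialkoxyaryl group migrates to oxygen, followed by transesterification of the formate with methanol.

**Aryne precursor for rings B and D**

Step 3
Reactants: 5 3,4,5-trihydroxybenzaldehyde
Product: 6 3,5-dihydroxy-4-(methoxymethoxy)benzaldehyde
Conditions: MOMCl (1.0 equiv), i-Pr2NEt (1.05 equiv), DMF, −10 °C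
Reagents that add atoms: chloromethyl methyl ether COCCl
Why: selective Williamson-type O-alkylation; the 4-OH is para to the formyl group and the most acidic, so one equivalent of base forms its phenoxide and only that oxygen is alkylated.

Step 4
Reactants: 6 3,5-dihydroxy-4-(methoxymethoxy)benzaldehyde
Product: 7 3,5-bis(benzyloxy)-4-(methoxymethoxy)benzaldehyde
Conditions: BnBr, K2CO3, DMF, rt
Reagents that add atoms: benzyl bromide BrCc1ccccc1
Why: Williamson etherification of the two remaining phenols under basic conditions that leave the MOM acetal untouched.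

Step 5
Reactants: 7 3,5-bis(benzyloxy)-4-(methoxymethoxy)benzaldehyde
Product: 9 3,5-bis(benzyloxy)-4-(methoxymethoxy)phenol, via aryl formate 8 (not isolated)
Conditions: mCPBA, CH2Cl2, 0 °C to rt; then K2CO3 (cat.), MeOH, rt
Reagents that add atoms: meta-chloroperoxybenzoic acid OOC(=O)c1cccc(Cl)c1
Why: Baeyer–Villiger oxidation with migration of the trialkoxyaryl group, then methanolysis of the formate.

Step 6
Reactants: 9 3,5-bis(benzyloxy)-4-(methoxymethoxy)phenol
Product: 10 3,5-bis(benzyloxy)-2-bromo-4-(methoxymethoxy)phenol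
Conditions: NBS (1.0 equiv), CH2Cl2, −78 to −40 °C
Reagents that add atoms: N-bromosuccinimide O=C1CCC(=O)N1Br
Why: electrophilic aromatic bromination ortho to the free hydroxyl; the para position is blocked and the two ortho positions are equivalent, so one equivalent at low temperature should stop at a single monobromide.

Step 7
Reactants: 10 3,5-bis(benzyloxy)-2-bromo-4-(methoxymethoxy)phenol
Product: 13 3,5-bis(benzyloxy)-4-(methoxymethoxy)-2-(trimethylsilyl)phenyl triflate, via silyl ether 11 (not isolated), via lithium phenoxide 12 (not isolated)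
Conditions: HMDS, THF, 65 °C, then evaporation; n-BuLi, THF, −100 °C; Tf2O, −100 to −78 °C
Reagents that add atoms: hexamethyldisilazane C[Si](C)(C)N[Si](C)(C)C; triflic anhydride O=S(=O)(OS(=O)(=O)C(F)(F)F)C(F)(F)F
Why: O-silylation, bromine–lithium exchange and retro-Brook rearrangement (1,3 shift of silicon from O to C) give the ortho-silyl phenoxide, which is triflated in the same flask; this is the standard entry to 2-silylaryl triflates.

**Aryne precursor for rings C, G and H**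

Step 8
Reactants: 5 3,4,5-trihydroxybenzaldehyde
Product: 14 3,4,5-tris(benzyloxy)benzaldehyde
Conditions: BnBr, K2CO3, DMF, 60 °C
Reagents that add atoms: benzyl bromide BrCc1ccccc1
Why: exhaustive Williamson etherification of the three phenols.

Step 9
Reactants: 14 3,4,5-tris(benzyloxy)benzaldehyde
Product: 16 3,4,5-tris(benzyloxy)phenol, via aryl formate 15 (not isolated)
Conditions: mCPBA, CH2Cl2, 0 °C to rt; then K2CO3 (cat.), MeOH, rt
Reagents that add atoms: meta-chloroperoxybenzoic acid OOC(=O)c1cccc(Cl)c1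
Why: Baeyer–Villiger oxidation with aryl migration, then methanolysis of the formate.

Step 10
Reactants: 16 3,4,5-tris(benzyloxy)phenol
Product: 17 3,4,5-tris(benzyloxy)-2-bromophenol
Conditions: NBS (1.0 equiv), CH2Cl2, −78 to −40 °C
Reagents that add atoms: N-bromosuccinimide O=C1CCC(=O)N1Br
Why: electrophilic bromination ortho to the hydroxyl of a symmetrical phenol whose para position is blocked.

Step 11
Reactants: 17 3,4,5-tris(benzyloxy)-2-bromophenol
Product: 20 3,4,5-tris(benzyloxy)-2-(trimethylsilyl)phenyl triflate, via silyl ether 18 (not isolated), via lithium phenoxide 19 (not isolated)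
Conditions: HMDS, THF, 65 °C, then evaporation; n-BuLi, THF, −100 °C; Tf2O, −100 to −78 °C
Reagents that add atoms: hexamethyldisilazane C[Si](C)(C)N[Si](C)(C)C; triflic anhydride O=S(=O)(OS(=O)(=O)C(F)(F)F)C(F)(F)F
Why: bromine–lithium exchange, retro-Brook rearrangement and in situ triflation, as in step 7; at −100 °C exchange is much faster than benzylic deprotonation.

**Aryne precursor for ring F**

Step 12
Reactants: 5 3,4,5-trihydroxybenzaldehyde
Product: 21 7-hydroxy-2,2-diphenyl-1,3-benzodioxole-5-carbaldehyde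
Conditions: Ph2CCl2, K2CO3, MeCN, rt
Reagents that add atoms: dichlorodiphenylmethane ClC(Cl)(c1ccccc1)c1ccccc1
Why: ketal formation by double O-alkylation; the dichloride can only bridge two adjacent hydroxyls, and the two vicinal pairs are equivalent by symmetry, so one monoketal with one free hydroxyl results.

Step 13
Reactants: 21 7-hydroxy-2,2-diphenyl-1,3-benzodioxole-5-carbaldehyde
Product: 22 7-(methoxymethoxy)-2,2-diphenyl-1,3-benzodioxole-5-carbaldehyde
Conditions: MOMCl, i-Pr2NEt, CH2Cl2, 0 °C to rt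
Reagents that add atoms: chloromethyl methyl ether COCCl
Why: O-alkylation of the only free phenol to the MOM acetal.

Step 14
Reactants: 22 7-(methoxymethoxy)-2,2-diphenyl-1,3-benzodioxole-5-carbaldehyde
Product: 24 7-(methoxymethoxy)-2,2-diphenyl-1,3-benzodioxol-5-ol, via aryl formate 23 (not isolated)
Conditions: mCPBA, CH2Cl2, 0 °C to rt; then K2CO3 (cat.), MeOH, rt
Reagents that add atoms: meta-chloroperoxybenzoic acid OOC(=O)c1cccc(Cl)c1
Why: Baeyer–Villiger oxidation with aryl migration, then methanolysis; ketal and MOM ether tolerate the weakly acidic peracid at low temperature.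

Step 15
Reactants: 24 7-(methoxymethoxy)-2,2-diphenyl-1,3-benzodioxol-5-ol
Product: 25 7-(methoxymethoxy)-2,2-diphenyl-1,3-benzodioxol-5-yl N-isopropylcarbamate
Conditions: i-PrNCO, Et3N (cat.), CH2Cl2, rt
Reagents that add atoms: isopropyl isocyanate CC(C)N=C=O
Why: base-catalysed addition of the phenol to the isocyanate installs a strong, later cleavable directing group.

Step 16
Reactants: 25 7-(methoxymethoxy)-2,2-diphenyl-1,3-benzodioxol-5-yl N-isopropylcarbamate
Product: 29 7-(methoxymethoxy)-2,2-diphenyl-6-(trimethylsilyl)-1,3-benzodioxol-5-yl N-isopropylcarbamate, via N-silyl carbamate 26 (not isolated), via aryllithium 27 (not isolated), via bis-silyl carbamate 28 (not isolated)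
Conditions: TBSOTf, TMEDA, Et2O, 0 °C to rt; n-BuLi, TMEDA, −78 °C; TMSCl, −78 °C to rt; aq. NaHSO4
Reagents that add atoms: chlorotrimethylsilane C[Si](C)(C)Cl
Why: directed ortho-metalation of the in situ N-silylated carbamate; the carbamate and the chelating MOM ether should direct n-BuLi to the carbon between them, the ketal oxygen on the other side being shielded by its two phenyl groups, and should some of the other ortho isomer form it gives an aryne that is attacked at the same carbon and need not be removed.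

Step 17
Reactants: 29 7-(methoxymethoxy)-2,2-diphenyl-6-(trimethylsilyl)-1,3-benzodioxol-5-yl N-isopropylcarbamate
Product: 31 7-(methoxymethoxy)-2,2-diphenyl-6-(trimethylsilyl)-1,3-benzodioxol-5-yl triflate, via silyl phenol 30 (not isolated)
Conditions: Et2NH, DBU, MeCN, 40 °C; then PhNTf2, rt
Reagents that add atoms: N-phenylbis(trifluoromethanesulfonimide) O=S(=O)(N(c1ccccc1)S(=O)(=O)C(F)(F)F)C(F)(F)F
Why: base-induced elimination of the N–H carbamate to the phenoxide (the isocyanate is trapped by diethylamine) and O-triflation in one pot, the established carbamate-to-silyl-triflate sequence.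

**Chain assembly**

Step 18
Reactants: 4 2,4,6-tris(benzyloxy)phenol; 13 3,5-bis(benzyloxy)-4-(methoxymethoxy)-2-(trimethylsilyl)phenyl triflate
Product: 33 A–B dimer MOM ether, via benzyne 32 (not isolated)
Conditions: CsF, MeCN–toluene (3:1), rt
Reagents that add atoms: none
Why: fluoride-induced 1,2-elimination gives the aryne, and aryne O-arylation follows; the cesium phenoxide adds to C1, remote from the C3 benzyloxy group that distorts and polarises the triple bond, and the C2 anion is protonated by the medium.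

Step 19
Reactants: 33 A–B dimer MOM ether
Product: 34 A–B dimer phenol
Conditions: conc. HCl (cat.), MeOH–THF, 45 °C
Reagents that add atoms: none
Why: acid-catalysed acetal exchange removes the MOM group as dimethoxymethane; benzyl and diaryl ethers are stable.

Step 20
Reactants: 34 A–B dimer phenol; 20 3,4,5-tris(benzyloxy)-2-(trimethylsilyl)phenyl triflate
Product: 38 A–B–C trimer iodide, via potassium phenoxide 35 (not isolated), via benzyne 36 (not isolated), via aryl potassium 37 (not isolated)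
Conditions: KN(SiMe3)2, THF, 0 °C; then 20, n-C4F9I, KF, 18-crown-6, THF, 0 °C to rt, dark, argon
Reagents that add atoms: nonafluoro-1-iodobutane FC(F)(F)C(F)(F)C(F)(F)C(F)(F)I
Why: Proposed new method: fluoride removes the silyl group of 20 and triflate leaves to give benzyne 36, and the preformed phenoxide 35 adds through oxygen to C1, because the C3 benzyloxy group distorts and polarises the triple bond so that charge builds up on C2 next to the C–O bond. With no proton donor present (no free phenol, no acetonitrile) the C2 anion 37 attacks the iodine of C4F9I; the perfluorobutyl anion leaves and decays to octafluorobutene and fluoride, which carries the chain. The closest known reaction types are fluoride-induced O-arylation of phenols with 2-silylaryl triflates and three-component aryne couplings in which a heteroatom nucleophile and a halogen donor add across the triple bond. No ring is closed and no stereocentre is formed; the C1–O and C2–I bonds of ring C are made in one operation. The step needs attack at C1 and not C2, secured by the C3 alkoxy group, and iodine capture and not protonation, secured by the aprotic medium and excess iodine donor. Light is excluded to suppress electron-transfer perfluoroalkylation of the phenoxide.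

Step 21
Reactants: 38 A–B–C trimer iodide
Product: 41 A–B–C trimer phenol, via arylmagnesium chloride 39 (not isolated), via dimethyl boronate 40 (not isolated)
Conditions: i-PrMgCl·LiCl, THF, −40 °C; B(OMe)3, −40 to 0 °C; AcOH, 30% aq. H2O2, 0 °C to rt
Reagents that add atoms: hydrogen peroxide OO
Why: iodine–magnesium exchange (fast at a carbon flanked by two oxygens), borylation and oxidative 1,2-migration from boron to oxygen turn the C–I bond into C–OH; the acidic peroxide work-up avoids alkaline oxidation of the electron-rich phenol.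

Step 22
Reactants: 41 A–B–C trimer phenol; 13 3,5-bis(benzyloxy)-4-(methoxymethoxy)-2-(trimethylsilyl)phenyl triflate
Product: 42 A–B–C–D tetramer MOM ether
Conditions: CsF, MeCN–toluene (3:1), rt to 40 °C
Reagents that add atoms: none
Why: aryne O-arylation in which fluoride releases benzyne 32 from 13 exactly as in step 18; arynes accept the hindered 2,6-dioxygenated phenoxide, and the C3 benzyloxy group again directs it to C1, the C2 anion being protonated by the medium.

Step 23
Reactants: 42 A–B–C–D tetramer MOM ether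
Product: 43 A–B–C–D tetramer phenol
Conditions: conc. HCl (cat.), MeOH–THF, 45 °C
Reagents that add atoms: none
Why: acid-catalysed acetal exchange frees the 4-OH of ring D.

Step 24
Reactants: 44 squaric acid dichloride
Product: 45 3-chloro-4-methoxycyclobut-3-ene-1,2-dione
Conditions: MeOH (1.0 equiv), CH2Cl2, 0 °C to rt, N2 sweep
Reagents that add atoms: methanol CO
Why: addition–elimination at a vinylogous acid chloride; the methoxy group introduced first is a vinylogous ester donor that deactivates the second C–Cl, so one equivalent of methanol should stop at the ester chloride.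

Step 25
Reactants: 43 A–B–C–D tetramer phenol; 45 3-chloro-4-methoxycyclobut-3-ene-1,2-dione
Product: 46 tetramer aryl methyl squarate
Conditions: Et3N, CH2Cl2, −20 °C to rt
Reagents that add atoms: none
Why: addition–elimination of the hindered phenoxide at the chlorine-bearing carbon; chloride is a far better leaving group than methoxide, and the ring D oxygen becomes bonded to the carbon that will be C1 of ring E without any metal-mediated coupling.

Step 26
Reactants: 46 tetramer aryl methyl squarate; 47 methyl vinyl ether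
Product: 50 racemic 4-methoxy-4-(1-methoxyvinyl)cyclobutenone, via methoxyvinyllithium 48 (not isolated), via lithium alkoxide 49 (not isolated)
Conditions: 47, t-BuLi, THF, −78 to 0 °C; then 46, THF, −78 °C; MeOTf, −78 to −20 °C
Reagents that add atoms: methyl triflate COS(=O)(=O)C(F)(F)F
Why: 1,2-addition of the hard vinyllithium to the more electrophilic carbonyl, the one next to the methoxy-bearing carbon; it is the vinylogous ester of the weaker aryloxy donor and is not shielded by the 2,6-bis(benzyloxy)aryl group, and methyl triflate caps the tertiary alkoxide before anion-accelerated ring opening can start.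

Step 27
Reactants: 50 racemic 4-methoxy-4-(1-methoxyvinyl)cyclobutenone
Product: 53 A–B–C–D–E pentamer phenol, via dienylketene 51 (not isolated), via cyclohexadienone 52 (not isolated)
Conditions: toluene, 110 °C
Reagents that add atoms: none
Why: Moore rearrangement; conrotatory 4π opening with the 4-methoxy group turning outward places the methoxyvinyl group cis to the ketene, 6π electrocyclisation closes ring E between the ketene carbon and the vinyl CH2, and tautomerisation gives the phenol with its OH next to the aryloxy carbon.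

Step 28
Reactants: 53 A–B–C–D–E pentamer phenol; 31 7-(methoxymethoxy)-2,2-diphenyl-6-(trimethylsilyl)-1,3-benzodioxol-5-yl triflate
Product: 55 A-to-F hexamer MOM ether, via aryne 54 (not isolated)
Conditions: CsF, MeCN–toluene (3:1), rt
Reagents that add atoms: none
Why: aryne O-arylation; the phenoxide adds to C5 of the 5,6-didehydrobenzodioxole, remote from the MOM ether on C7, and the C6 anion is protonated.

Step 29
Reactants: 55 A-to-F hexamer MOM ether
Product: 56 A-to-F hexamer phenol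
Conditions: conc. HCl (cat.), MeOH–THF, rt
Reagents that add atoms: none
Why: mild acid-catalysed acetal exchange removes the MOM group; the diphenylmethylene ketal needs much stronger acid and should stay.

Step 30
Reactants: 56 A-to-F hexamer phenol; 20 3,4,5-tris(benzyloxy)-2-(trimethylsilyl)phenyl triflate
Product: 59 A-to-G heptamer iodide, via potassium phenoxide 57 (not isolated), via aryl potassium 58 (not isolated)
Conditions: KN(SiMe3)2, THF, 0 °C; then 20, n-C4F9I, KF, 18-crown-6, THF, 0 °C to rt, dark, argon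
Reagents that add atoms: nonafluoro-1-iodobutane FC(F)(F)C(F)(F)C(F)(F)C(F)(F)I
Why: Proposed new method: as in step 20, fluoride releases benzyne 36 from 20, the preformed phenoxide 57 adds to its C1 (directed by the C3 benzyloxy group) and the C2 anion 58, having no proton source, abstracts iodine from C4F9I; the closest known reaction types are aryne O-arylation of phenols and three-component aryne couplings of a heteroatom nucleophile with a halogen donor.

Step 31
Reactants: 59 A-to-G heptamer iodide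
Product: 62 A-to-G heptamer phenol, via arylmagnesium chloride 60 (not isolated), via dimethyl boronate 61 (not isolated)
Conditions: i-PrMgCl·LiCl, THF, −40 °C; B(OMe)3, −40 to 0 °C; AcOH, 30% aq. H2O2, 0 °C to rt
Reagents that add atoms: hydrogen peroxide OO
Why: iodine–magnesium exchange, borylation and oxidation convert C–I into C–OH as in step 21; ketal, methyl, benzyl and diaryl ethers are inert to the Grignard reagent at −40 °C.

Step 32
Reactants: 62 A-to-G heptamer phenol; 20 3,4,5-tris(benzyloxy)-2-(trimethylsilyl)phenyl triflate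
Product: 63 fully protected octamer
Conditions: CsF, MeCN–toluene (3:1), rt to 40 °C
Reagents that add atoms: none
Why: aryne O-arylation of the hindered ring G phenoxide at C1 of benzyne 36, released from 20 by fluoride as in step 20, with protonation of C2 by the medium, completes the chain.

Step 33
Reactants: 63 fully protected octamer
Product: 64 octamer with ring E as its trimethyl ether
Conditions: H2 (4 bar), Pd(OH)2/C, THF–MeOH, rt, then handling under argon
Reagents that add atoms: none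
Why: hydrogenolysis of the sixteen benzylic C–O bonds and of the doubly benzylic diphenylmethylene ketal; aryl methyl and diaryl ethers are not cleaved.

Step 34
Reactants: 64 octamer with ring E as its trimethyl ether
Product: 65 CNP0309601.0
Conditions: BBr3 (excess), CH2Cl2, −78 °C to rt; MeOH, then water; argon throughout
Reagents that add atoms: none
Why: Lewis acid demethylation; BBr3 coordinates the methyl ether oxygens and bromide removes the methyl groups, diaryl ethers are stable, and the borate esters formed on the free phenols are hydrolysed on work-up.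

**Compound list**

1 | 2,4,6-trihydroxybenzaldehyde | O=Cc1c(O)cc(O)cc1O | starting material
2 | 2,4,6-tris(benzyloxy)benzaldehyde | O=Cc1c(OCc2ccccc2)cc(OCc2ccccc2)cc1OCc2ccccc2 | intermediate
3 | 2,4,6-tris(benzyloxy)phenyl formate | O=COc1c(OCc2ccccc2)cc(OCc2ccccc2)cc1OCc2ccccc2 | intermediate
4 | 2,4,6-tris(benzyloxy)phenol | Oc1c(OCc2ccccc2)cc(OCc2ccccc2)cc1OCc2ccccc2 | intermediate
5 | 3,4,5-trihydroxybenzaldehyde | O=Cc1cc(O)c(O)c(O)c1 | starting material
6 | 3,5-dihydroxy-4-(methoxymethoxy)benzaldehyde | O=Cc1cc(O)c(OCOC)c(O)c1 | intermediate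
7 | 3,5-bis(benzyloxy)-4-(methoxymethoxy)benzaldehyde | O=Cc1cc(OCc2ccccc2)c(OCOC)c(OCc2ccccc2)c1 | intermediate
8 | 3,5-bis(benzyloxy)-4-(methoxymethoxy)phenyl formate | O=COc1cc(OCc2ccccc2)c(OCOC)c(OCc2ccccc2)c1 | intermediate
9 | 3,5-bis(benzyloxy)-4-(methoxymethoxy)phenol | Oc1cc(OCc2ccccc2)c(OCOC)c(OCc2ccccc2)c1 | intermediate
10 | 3,5-bis(benzyloxy)-2-bromo-4-(methoxymethoxy)phenol | Oc1cc(OCc2ccccc2)c(OCOC)c(OCc2ccccc2)c1Br | intermediate
11 | [3,5-bis(benzyloxy)-2-bromo-4-(methoxymethoxy)phenoxy]trimethylsilane | C[Si](C)(C)Oc1cc(OCc2ccccc2)c(OCOC)c(OCc2ccccc2)c1Br | intermediate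
12 | lithium 3,5-bis(benzyloxy)-4-(methoxymethoxy)-2-(trimethylsilyl)phenoxide | [Li+].[O-]c1cc(OCc2ccccc2)c(OCOC)c(OCc2ccccc2)c1[Si](C)(C)C | intermediate
13 | 3,5-bis(benzyloxy)-4-(methoxymethoxy)-2-(trimethylsilyl)phenyl triflate | FC(F)(F)S(=O)(=O)Oc1cc(OCc2ccccc2)c(OCOC)c(OCc2ccccc2)c1[Si](C)(C)C | intermediate
14 | 3,4,5-tris(benzyloxy)benzaldehyde | O=Cc1cc(OCc2ccccc2)c(OCc2ccccc2)c(OCc2ccccc2)c1 | intermediate
15 | 3,4,5-tris(benzyloxy)phenyl formate | O=COc1cc(OCc2ccccc2)c(OCc2ccccc2)c(OCc2ccccc2)c1 | intermediate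
16 | 3,4,5-tris(benzyloxy)phenol | Oc1cc(OCc2ccccc2)c(OCc2ccccc2)c(OCc2ccccc2)c1 | intermediate
17 | 3,4,5-tris(benzyloxy)-2-bromophenol | Oc1cc(OCc2ccccc2)c(OCc2ccccc2)c(OCc2ccccc2)c1Br | intermediate
18 | [3,4,5-tris(benzyloxy)-2-bromophenoxy]trimethylsilane | C[Si](C)(C)Oc1cc(OCc2ccccc2)c(OCc2ccccc2)c(OCc2ccccc2)c1Br | intermediate
19 | lithium 3,4,5-tris(benzyloxy)-2-(trimethylsilyl)phenoxide | [Li+].[O-]c1cc(OCc2ccccc2)c(OCc2ccccc2)c(OCc2ccccc2)c1[Si](C)(C)C | intermediate
20 | 3,4,5-tris(benzyloxy)-2-(trimethylsilyl)phenyl triflate | FC(F)(F)S(=O)(=O)Oc1cc(OCc2ccccc2)c(OCc2ccccc2)c(OCc2ccccc2)c1[Si](C)(C)C | intermediate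
21 | 7-hydroxy-2,2-diphenyl-1,3-benzodioxole-5-carbaldehyde | O=Cc1cc(O)c2OC(c3ccccc3)(c3ccccc3)Oc2c1 | intermediate
22 | 7-(methoxymethoxy)-2,2-diphenyl-1,3-benzodioxole-5-carbaldehyde | O=Cc1cc(OCOC)c2OC(c3ccccc3)(c3ccccc3)Oc2c1 | intermediate
23 | 7-(methoxymethoxy)-2,2-diphenyl-1,3-benzodioxol-5-yl formate | O=COc1cc(OCOC)c2OC(c3ccccc3)(c3ccccc3)Oc2c1 | intermediate
24 | 7-(methoxymethoxy)-2,2-diphenyl-1,3-benzodioxol-5-ol | Oc1cc(OCOC)c2OC(c3ccccc3)(c3ccccc3)Oc2c1 | intermediate
25 | 7-(methoxymethoxy)-2,2-diphenyl-1,3-benzodioxol-5-yl N-isopropylcarbamate | CC(C)NC(=O)Oc1cc(OCOC)c2OC(c3ccccc3)(c3ccccc3)Oc2c1 | intermediate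
26 | N-(tert-butyldimethylsilyl) derivative of carbamate 25 | CC(C)N([Si](C)(C)C(C)(C)C)C(=O)Oc1cc(OCOC)c2OC(c3ccccc3)(c3ccccc3)Oc2c1 | intermediate
27 | 6-lithio derivative of N-silyl carbamate 26 | CC(C)N([Si](C)(C)C(C)(C)C)C(=O)Oc1c([Li])c(OCOC)c2OC(c3ccccc3)(c3ccccc3)Oc2c1 | intermediate
28 | 6-(trimethylsilyl) derivative of N-silyl carbamate 26 | CC(C)N([Si](C)(C)C(C)(C)C)C(=O)Oc1c([Si](C)(C)C)c(OCOC)c2OC(c3ccccc3)(c3ccccc3)Oc2c1 | intermediate
29 | 7-(methoxymethoxy)-2,2-diphenyl-6-(trimethylsilyl)-1,3-benzodioxol-5-yl N-isopropylcarbamate | CC(C)NC(=O)Oc1c([Si](C)(C)C)c(OCOC)c2OC(c3ccccc3)(c3ccccc3)Oc2c1 | intermediate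
30 | 7-(methoxymethoxy)-2,2-diphenyl-6-(trimethylsilyl)-1,3-benzodioxol-5-ol | Oc1c([Si](C)(C)C)c(OCOC)c2OC(c3ccccc3)(c3ccccc3)Oc2c1 | intermediate
31 | 7-(methoxymethoxy)-2,2-diphenyl-6-(trimethylsilyl)-1,3-benzodioxol-5-yl triflate | FC(F)(F)S(=O)(=O)Oc1c([Si](C)(C)C)c(OCOC)c2OC(c3ccccc3)(c3ccccc3)Oc2c1 | intermediate
32 | 3,5-bis(benzyloxy)-4-(methoxymethoxy)benzyne (triple bond C1–C2) | C1#CC(OCc2ccccc2)=C(OCOC)C(OCc2ccccc2)=C1 | intermediate
33 | A–B dimer MOM ether, 1,3-bis(benzyloxy)-2-(methoxymethoxy)-5-[2,4,6-tris(benzyloxy)phenoxy]benzene | c1(OCc2ccccc2)cc(OCc2ccccc2)cc(OCc2ccccc2)c1Oc1cc(OCc2ccccc2)c(c(OCc2ccccc2)c1)OCOC | intermediate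
34 | A–B dimer phenol, 2,6-bis(benzyloxy)-4-[2,4,6-tris(benzyloxy)phenoxy]phenol | c1(OCc2ccccc2)cc(OCc2ccccc2)cc(OCc2ccccc2)c1Oc1cc(OCc2ccccc2)c(c(OCc2ccccc2)c1)O | intermediate
35 | potassium phenoxide of dimer 34 | c1(OCc2ccccc2)cc(OCc2ccccc2)cc(OCc2ccccc2)c1Oc1cc(OCc2ccccc2)c(c(OCc2ccccc2)c1)[O-].[K+] | intermediate
36 | 3,4,5-tris(benzyloxy)benzyne (triple bond C1–C2) | C1#CC(OCc2ccccc2)=C(OCc2ccccc2)C(OCc2ccccc2)=C1 | intermediate
37 | A–B–C trimer aryl potassium: ring B oxygen on C1 of ring C, carbanion on C2 | c1(OCc2ccccc2)cc(OCc2ccccc2)cc(OCc2ccccc2)c1Oc1cc(OCc2ccccc2)c(c(OCc2ccccc2)c1)Oc1cc(OCc2ccccc2)c(OCc2ccccc2)c(OCc2ccccc2)[c-]1.[K+] | intermediate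
38 | A–B–C trimer iodide: dimer 34 O-arylated with 3,4,5-tris(benzyloxy)-2-iodophenyl (ring C, iodine on C2) | c1(OCc2ccccc2)cc(OCc2ccccc2)cc(OCc2ccccc2)c1Oc1cc(OCc2ccccc2)c(c(OCc2ccccc2)c1)Oc1cc(OCc2ccccc2)c(OCc2ccccc2)c(OCc2ccccc2)c1I | intermediate
39 | trimer arylmagnesium chloride (MgCl on C2 of ring C) | c1(OCc2ccccc2)cc(OCc2ccccc2)cc(OCc2ccccc2)c1Oc1cc(OCc2ccccc2)c(c(OCc2ccccc2)c1)Oc1cc(OCc2ccccc2)c(OCc2ccccc2)c(OCc2ccccc2)c1[Mg]Cl | intermediate
40 | trimer dimethyl boronate (B(OMe)2 on C2 of ring C) | c1(OCc2ccccc2)cc(OCc2ccccc2)cc(OCc2ccccc2)c1Oc1cc(OCc2ccccc2)c(c(OCc2ccccc2)c1)Oc1cc(OCc2ccccc2)c(OCc2ccccc2)c(OCc2ccccc2)c1B(OC)OC | intermediate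
41 | A–B–C trimer phenol (OH on C2 of ring C) | c1(OCc2ccccc2)cc(OCc2ccccc2)cc(OCc2ccccc2)c1Oc1cc(OCc2ccccc2)c(c(OCc2ccccc2)c1)Oc1cc(OCc2ccccc2)c(OCc2ccccc2)c(OCc2ccccc2)c1O | intermediate
42 | A–B–C–D tetramer MOM ether: 41 O-arylated on the ring C C2 oxygen with 3,5-bis(benzyloxy)-4-(methoxymethoxy)phenyl (ring D) | c1(OCc2ccccc2)cc(OCc2ccccc2)cc(OCc2ccccc2)c1Oc1cc(OCc2ccccc2)c(c(OCc2ccccc2)c1)Oc1cc(OCc2ccccc2)c(OCc2ccccc2)c(OCc2ccccc2)c1Oc1cc(OCc2ccccc2)c(c(OCc2ccccc2)c1)OCOC | intermediate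
43 | A–B–C–D tetramer phenol (free 4-OH on ring D) | c1(OCc2ccccc2)cc(OCc2ccccc2)cc(OCc2ccccc2)c1Oc1cc(OCc2ccccc2)c(c(OCc2ccccc2)c1)Oc1cc(OCc2ccccc2)c(OCc2ccccc2)c(OCc2ccccc2)c1Oc1cc(OCc2ccccc2)c(c(OCc2ccccc2)c1)O | intermediate
44 | squaric acid dichloride, 3,4-dichlorocyclobut-3-ene-1,2-dione | O=C1C(=O)C(Cl)=C1Cl | starting material
45 | 3-chloro-4-methoxycyclobut-3-ene-1,2-dione | O=C1C(=O)C(OC)=C1Cl | intermediate
46 | tetramer aryl methyl squarate: 3-methoxy-4-(aryloxy)cyclobut-3-ene-1,2-dione, aryloxy = ring D oxygen of 43 | c1(OCc2ccccc2)cc(OCc2ccccc2)cc(OCc2ccccc2)c1Oc1cc(OCc2ccccc2)c(c(OCc2ccccc2)c1)Oc1cc(OCc2ccccc2)c(OCc2ccccc2)c(OCc2ccccc2)c1Oc1cc(OCc2ccccc2)c(c(OCc2ccccc2)c1)OC1=C(OC)C(=O)C1=O | intermediate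
47 | methyl vinyl ether | COC=C | starting material
48 | 1-methoxyvinyllithium | [Li]C(=C)OC | intermediate
49 | lithium alkoxide from addition to the carbonyl next to the methoxy-bearing carbon of 46 (racemic) | c1(OCc2ccccc2)cc(OCc2ccccc2)cc(OCc2ccccc2)c1Oc1cc(OCc2ccccc2)c(c(OCc2ccccc2)c1)Oc1cc(OCc2ccccc2)c(OCc2ccccc2)c(OCc2ccccc2)c1Oc1cc(OCc2ccccc2)c(c(OCc2ccccc2)c1)OC1=C(OC)C([O-])(C(=C)OC)C1=O.[Li+] | intermediate
50 | racemic 2-(tetramer aryloxy)-3,4-dimethoxy-4-(1-methoxyvinyl)cyclobut-2-en-1-one | c1(OCc2ccccc2)cc(OCc2ccccc2)cc(OCc2ccccc2)c1Oc1cc(OCc2ccccc2)c(c(OCc2ccccc2)c1)Oc1cc(OCc2ccccc2)c(OCc2ccccc2)c(OCc2ccccc2)c1Oc1cc(OCc2ccccc2)c(c(OCc2ccccc2)c1)OC1=C(OC)C(OC)(C(=C)OC)C1=O | intermediate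
51 | (Z)-dienylketene: 2-(tetramer aryloxy)-3,4,5-trimethoxyhexa-1,3,5-trien-1-one | c1(OCc2ccccc2)cc(OCc2ccccc2)cc(OCc2ccccc2)c1Oc1cc(OCc2ccccc2)c(c(OCc2ccccc2)c1)Oc1cc(OCc2ccccc2)c(OCc2ccccc2)c(OCc2ccccc2)c1Oc1cc(OCc2ccccc2)c(c(OCc2ccccc2)c1)OC(=C=O)/C(OC)=C(OC)\C(OC)=C | intermediate
52 | 2-(tetramer aryloxy)-3,4,5-trimethoxycyclohexa-2,4-dien-1-one | c1(OCc2ccccc2)cc(OCc2ccccc2)cc(OCc2ccccc2)c1Oc1cc(OCc2ccccc2)c(c(OCc2ccccc2)c1)Oc1cc(OCc2ccccc2)c(OCc2ccccc2)c(OCc2ccccc2)c1Oc1cc(OCc2ccccc2)c(c(OCc2ccccc2)c1)OC1=C(OC)C(OC)=C(OC)CC1=O | intermediate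
53 | A–B–C–D–E pentamer phenol: ring E = 2-hydroxy-4,5,6-trimethoxyphenyl on the ring D C4 oxygen (free OH on C2 of ring E) | c1(OCc2ccccc2)cc(OCc2ccccc2)cc(OCc2ccccc2)c1Oc1cc(OCc2ccccc2)c(c(OCc2ccccc2)c1)Oc1cc(OCc2ccccc2)c(OCc2ccccc2)c(OCc2ccccc2)c1Oc1cc(OCc2ccccc2)c(c(OCc2ccccc2)c1)Oc1c(OC)c(OC)c(OC)cc1O | intermediate
54 | 5,6-didehydro-7-(methoxymethoxy)-2,2-diphenyl-1,3-benzodioxole (ring F aryne) | C1#CC(OCOC)=C2OC(c3ccccc3)(c3ccccc3)OC2=C1 | intermediate
55 | A-to-F hexamer MOM ether: 53 O-arylated on the ring E C2 oxygen with 7-(methoxymethoxy)-2,2-diphenyl-1,3-benzodioxol-5-yl (ring F) | c1(OCc2ccccc2)cc(OCc2ccccc2)cc(OCc2ccccc2)c1Oc1cc(OCc2ccccc2)c(c(OCc2ccccc2)c1)Oc1cc(OCc2ccccc2)c(OCc2ccccc2)c(OCc2ccccc2)c1Oc1cc(OCc2ccccc2)c(c(OCc2ccccc2)c1)Oc1c(OC)c(OC)c(OC)cc1Oc1cc3OC(c2ccccc2)(c2ccccc2)Oc3c(c1)OCOC | intermediate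
56 | A-to-F hexamer phenol (free OH on C7 of the ring F benzodioxole) | c1(OCc2ccccc2)cc(OCc2ccccc2)cc(OCc2ccccc2)c1Oc1cc(OCc2ccccc2)c(c(OCc2ccccc2)c1)Oc1cc(OCc2ccccc2)c(OCc2ccccc2)c(OCc2ccccc2)c1Oc1cc(OCc2ccccc2)c(c(OCc2ccccc2)c1)Oc1c(OC)c(OC)c(OC)cc1Oc1cc3OC(c2ccccc2)(c2ccccc2)Oc3c(c1)O | intermediate
57 | potassium phenoxide of hexamer 56 | c1(OCc2ccccc2)cc(OCc2ccccc2)cc(OCc2ccccc2)c1Oc1cc(OCc2ccccc2)c(c(OCc2ccccc2)c1)Oc1cc(OCc2ccccc2)c(OCc2ccccc2)c(OCc2ccccc2)c1Oc1cc(OCc2ccccc2)c(c(OCc2ccccc2)c1)Oc1c(OC)c(OC)c(OC)cc1Oc1cc3OC(c2ccccc2)(c2ccccc2)Oc3c(c1)[O-].[K+] | intermediate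
58 | A-to-G heptamer aryl potassium: ring F oxygen on C1 of ring G, carbanion on C2 | c1(OCc2ccccc2)cc(OCc2ccccc2)cc(OCc2ccccc2)c1Oc1cc(OCc2ccccc2)c(c(OCc2ccccc2)c1)Oc1cc(OCc2ccccc2)c(OCc2ccccc2)c(OCc2ccccc2)c1Oc1cc(OCc2ccccc2)c(c(OCc2ccccc2)c1)Oc1c(OC)c(OC)c(OC)cc1Oc1cc3OC(c2ccccc2)(c2ccccc2)Oc3c(c1)Oc1cc(OCc2ccccc2)c(OCc2ccccc2)c(OCc2ccccc2)[c-]1.[K+] | intermediate
59 | A-to-G heptamer iodide: 56 O-arylated with 3,4,5-tris(benzyloxy)-2-iodophenyl (ring G, iodine on C2) | c1(OCc2ccccc2)cc(OCc2ccccc2)cc(OCc2ccccc2)c1Oc1cc(OCc2ccccc2)c(c(OCc2ccccc2)c1)Oc1cc(OCc2ccccc2)c(OCc2ccccc2)c(OCc2ccccc2)c1Oc1cc(OCc2ccccc2)c(c(OCc2ccccc2)c1)Oc1c(OC)c(OC)c(OC)cc1Oc1cc3OC(c2ccccc2)(c2ccccc2)Oc3c(c1)Oc1cc(OCc2ccccc2)c(OCc2ccccc2)c(OCc2ccccc2)c1I | intermediate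
60 | heptamer arylmagnesium chloride (MgCl on C2 of ring G) | c1(OCc2ccccc2)cc(OCc2ccccc2)cc(OCc2ccccc2)c1Oc1cc(OCc2ccccc2)c(c(OCc2ccccc2)c1)Oc1cc(OCc2ccccc2)c(OCc2ccccc2)c(OCc2ccccc2)c1Oc1cc(OCc2ccccc2)c(c(OCc2ccccc2)c1)Oc1c(OC)c(OC)c(OC)cc1Oc1cc3OC(c2ccccc2)(c2ccccc2)Oc3c(c1)Oc1cc(OCc2ccccc2)c(OCc2ccccc2)c(OCc2ccccc2)c1[Mg]Cl | intermediate
61 | heptamer dimethyl boronate (B(OMe)2 on C2 of ring G) | c1(OCc2ccccc2)cc(OCc2ccccc2)cc(OCc2ccccc2)c1Oc1cc(OCc2ccccc2)c(c(OCc2ccccc2)c1)Oc1cc(OCc2ccccc2)c(OCc2ccccc2)c(OCc2ccccc2)c1Oc1cc(OCc2ccccc2)c(c(OCc2ccccc2)c1)Oc1c(OC)c(OC)c(OC)cc1Oc1cc3OC(c2ccccc2)(c2ccccc2)Oc3c(c1)Oc1cc(OCc2ccccc2)c(OCc2ccccc2)c(OCc2ccccc2)c1B(OC)OC | intermediate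
62 | A-to-G heptamer phenol (OH on C2 of ring G) | c1(OCc2ccccc2)cc(OCc2ccccc2)cc(OCc2ccccc2)c1Oc1cc(OCc2ccccc2)c(c(OCc2ccccc2)c1)Oc1cc(OCc2ccccc2)c(OCc2ccccc2)c(OCc2ccccc2)c1Oc1cc(OCc2ccccc2)c(c(OCc2ccccc2)c1)Oc1c(OC)c(OC)c(OC)cc1Oc1cc3OC(c2ccccc2)(c2ccccc2)Oc3c(c1)Oc1cc(OCc2ccccc2)c(OCc2ccccc2)c(OCc2ccccc2)c1O | intermediate
63 | fully protected octamer: 62 O-arylated on the ring G C2 oxygen with 3,4,5-tris(benzyloxy)phenyl (ring H); sixteen benzyl ethers, one diphenylmethylene ketal, three methyl ethers | c1(OCc2ccccc2)cc(OCc2ccccc2)cc(OCc2ccccc2)c1Oc1cc(OCc2ccccc2)c(c(OCc2ccccc2)c1)Oc1cc(OCc2ccccc2)c(OCc2ccccc2)c(OCc2ccccc2)c1Oc1cc(OCc2ccccc2)c(c(OCc2ccccc2)c1)Oc1c(OC)c(OC)c(OC)cc1Oc1cc3OC(c2ccccc2)(c2ccccc2)Oc3c(c1)Oc1cc(OCc2ccccc2)c(OCc2ccccc2)c(OCc2ccccc2)c1Oc1cc(OCc2ccccc2)c(OCc2ccccc2)c(OCc2ccccc2)c1 | intermediate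
64 | octamer with all hydroxyls free except the three methyl ethers on C4, C5 and C6 of ring E | c1(O)cc(O)cc(O)c1Oc1cc(O)c(c(O)c1)Oc1cc(O)c(O)c(O)c1Oc1cc(O)c(c(O)c1)Oc1c(OC)c(OC)c(OC)cc1Oc1cc(O)c(O)c(c1)Oc1cc(O)c(O)c(O)c1Oc1cc(O)c(O)c(O)c1 | intermediate
65 | CNP0309601.0 | Oc1cc(O)c(Oc2cc(O)c(Oc3cc(O)c(O)c(O)c3Oc3cc(O)c(Oc4c(Oc5cc(O)c(O)c(Oc6cc(O)c(O)c(O)c6Oc6cc(O)c(O)c(O)c6)c5)cc(O)c(O)c4O)c(O)c3)c(O)c2)c(O)c1 | target

**Step count**

Total step count: 34.
Longest linear sequence: 21 steps (5 to 13 by steps 3 to 7, then steps 18 to 23 and 25 to 34).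

**Steps most likely to fail**

1. Step 20 (proposed new method). The C2 carbanion may be protonated faster than it abstracts iodine, by trace proton sources or by hydrogen transfer from a neighbouring benzylic C–H. The phenoxide may also be perfluoroalkylated by electron transfer. Either process leaves ring C without its handle on C2. Fallback, from 20 and 34 back to 38, with known reactions: the aryne from 20 (CsF, MeCN) is generated in the presence of I2 and inserts into the I–I bond to give 1,2-diiodo-3,4,5-tris(benzyloxy)benzene F1. Copper-catalysed Ullmann etherification of 34 with F1 (CuI, picolinic acid, K3PO4, DMSO, 90 °C) should engage the iodide next to the C–H position and spare the one flanked by the benzyloxy group, giving 38.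

2. Step 30 (proposed new method). The same loss of the carbanion to protonation or the same electron-transfer side reaction can occur, now on a precious hexamer. Fallback, from 56 directly to 63 (59 and 62 are by-passed), with known reactions: a G–H unit is made first and attached as a whole. Purchased 2,3,4-trihydroxybenzaldehyde is benzylated (BnBr, K2CO3, DMF) to 2,3,4-tris(benzyloxy)benzaldehyde F2, oxidised with mCPBA to 2,3,4-tris(benzyloxy)phenyl formate F3 and methanolysed to 2,3,4-tris(benzyloxy)phenol F4. N-Iodosuccinimide iodinates the only free ortho position to give 2,3,4-tris(benzyloxy)-6-iodophenol F5. Its oxygen is arylated with benzyne 36 from 20 (CsF, MeCN) to the G–H iodide F6. Ullmann coupling of 56 with F6 (CuI, N,N-dimethylglycine, Cs2CO3, dioxane, 100 °C) then gives 63.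

3. Step 26. The vinyllithium may add to the other carbonyl, which would put the ring E oxygens in the wrong order, or it may attack the aryloxy-bearing carbon by addition–elimination and expel the tetramer phenoxide. Fallback, from 43 back to 53, replacing ring construction by SNAr and Baeyer–Villiger oxidation: purchased 3,4,5-trimethoxybenzaldehyde is fluorinated with Selectfluor in MeCN (the two open positions are equivalent) to 2-fluoro-3,4,5-trimethoxybenzaldehyde F7. The cesium phenoxide of 43 displaces fluoride, activated by the ortho formyl group (Cs2CO3, DMSO, 110 °C), to give the pentamer aldehyde F8. mCPBA converts it into the pentamer formate F9, and K2CO3 in MeOH releases 53.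

Further compounds
F1 | step 20 | 1,2-diiodo-3,4,5-tris(benzyloxy)benzene | Ic1cc(OCc2ccccc2)c(OCc2ccccc2)c(OCc2ccccc2)c1I
F2 | step 30 | 2,3,4-tris(benzyloxy)benzaldehyde | O=Cc1ccc(OCc2ccccc2)c(OCc2ccccc2)c1OCc2ccccc2
F3 | step 30 | 2,3,4-tris(benzyloxy)phenyl formate | O=COc1ccc(OCc2ccccc2)c(OCc2ccccc2)c1OCc2ccccc2
F4 | step 30 | 2,3,4-tris(benzyloxy)phenol | Oc1ccc(OCc2ccccc2)c(OCc2ccccc2)c1OCc2ccccc2
F5 | step 30 | 2,3,4-tris(benzyloxy)-6-iodophenol | Oc1c(I)cc(OCc2ccccc2)c(OCc2ccccc2)c1OCc2ccccc2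
F6 | step 30 | G–H iodide, 1-iodo-3,4,5-tris(benzyloxy)-2-[3,4,5-tris(benzyloxy)phenoxy]benzene | Ic1cc(OCc2ccccc2)c(OCc2ccccc2)c(OCc2ccccc2)c1Oc1cc(OCc2ccccc2)c(OCc2ccccc2)c(OCc2ccccc2)c1
F7 | step 26 | 2-fluoro-3,4,5-trimethoxybenzaldehyde | O=Cc1cc(OC)c(OC)c(OC)c1F
F8 | step 26 | pentamer aldehyde: ring E = 2-formyl-4,5,6-trimethoxyphenyl on the ring D C4 oxygen of 43 | c1(OCc2ccccc2)cc(OCc2ccccc2)cc(OCc2ccccc2)c1Oc1cc(OCc2ccccc2)c(c(OCc2ccccc2)c1)Oc1cc(OCc2ccccc2)c(OCc2ccccc2)c(OCc2ccccc2)c1Oc1cc(OCc2ccccc2)c(c(OCc2ccccc2)c1)Oc1c(OC)c(OC)c(OC)cc1C=O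
F9 | step 26 | pentamer formate: ring E = 2-(formyloxy)-4,5,6-trimethoxyphenyl on the ring D C4 oxygen of 43 | c1(OCc2ccccc2)cc(OCc2ccccc2)cc(OCc2ccccc2)c1Oc1cc(OCc2ccccc2)c(c(OCc2ccccc2)c1)Oc1cc(OCc2ccccc2)c(OCc2ccccc2)c(OCc2ccccc2)c1Oc1cc(OCc2ccccc2)c(c(OCc2ccccc2)c1)Oc1c(OC)c(OC)c(OC)cc1OC=O
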